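**Retrosynthetic overview** (labdane numbering: decalin C1–C10, side chain C11–C16, C17 on C8, C18/C19 on C4, C20 on C10)
- Side chain: cut at C11=C12 (Wittig of a C11 aldehyde with the C12–C16 ylide from (R)-2-methylbutane-1,4-diol, then diimide). The C7=C8 olefin with C17 comes from the kinetic C7 enol triflate of a C8 ketone.
- The strategy rests on the C9–C10 bond. It joins the quaternary C10 of ring A to C9, the carbon between the C8 carbonyl and the C11 ester, so a C10 cation in a preformed ring A (C1–C5, C10) carrying the cis-2,3-diol can be trapped by the C8/C9 enol of a β-keto ester. This closes ring B (C5–C10) and sets C5, C9 and C10.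
- Ring A comes from ketoisophorone: acetoxylation at the CH2 next to the gem-dimethyl group (later C3), transfer hydrogenation with dynamic kinetic resolution (cis-diol), enone reduction/enol triflate, Negishi coupling (C5–C6), Blaise reaction (C8–C9).
- The diol goes through the cyclization as a cyclic carbonate (inert to SnCl4, oxygens not nucleophilic). C9 from the cyclization is kept. Ring A is made first, ring B second.

Key step: step 8

Assumption: in step 2 the (R,R) ligand is chosen on the usual model for this catalyst class, with the alkenyl carbon of the enone in the place of an aryl group; the (S,S) ligand would be used if the sense proved opposite.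

Step 1
Reactants: 1 ketoisophorone (2,6,6-trimethylcyclohex-2-ene-1,4-dione)
Product: 2 (±)-5-acetoxy-2,6,6-trimethylcyclohex-2-ene-1,4-dione
Conditions: Mn(OAc)3·2H2O (3 equiv), benzene, reflux (water separator)
Reagents that add atoms: manganese triacetate, CC(=O)O[Mn](OC(C)=O)OC(C)=O
Why: α'-acetoxylation of an enone by Mn(OAc)3: the trivalent manganese enolate can form only at C5 (the sole enolisable carbon, α' to the C4 carbonyl), and acetate is transferred there to give the racemate.

Step 2
Reactants: 2 (±)-5-acetoxy-2,6,6-trimethylcyclohex-2-ene-1,4-dione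
Product: 3 (4S,5R)-5-acetoxy-4-hydroxy-2,6,6-trimethylcyclohex-2-en-1-one (cis)
Conditions: RuCl[(R,R)-TsDPEN](p-cymene) (1 mol %), HCO2H–Et3N (5:2), DMF, 30 °C
Reagents that add atoms: none
Why: Ru–TsDPEN asymmetric transfer hydrogenation with dynamic kinetic resolution: only the C4 carbonyl is accessible (C1 lies between quaternary C6 and substituted C2), C5 should epimerise through its enol in the amine medium, and the catalyst should reduce the enantiomer whose preferred face is also anti to the acetoxy group, setting C4 (S) and C5 (R) as the cis pair; any 4-O-acetyl isomer from acyl shift converges in step 3.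

Step 3
Reactants: 3 (4S,5R)-5-acetoxy-4-hydroxy-2,6,6-trimethylcyclohex-2-en-1-one
Product: 4 (4S,5R)-4,5-dihydroxy-2,6,6-trimethylcyclohex-2-en-1-one (cis-diol)
Conditions: HCl (0.3 M) in MeOH, 0 → 23 °C
Reagents that add atoms: none
Why: acid-catalysed transesterification removes the acetate without a basic medium, in which the β-hydroxy ketone (C5–OH and C1=O across quaternary C6) could open by retro-aldol reaction.

Step 4
Reactants: 4 (4S,5R)-4,5-dihydroxy-2,6,6-trimethylcyclohex-2-en-1-one
Product: 5 (4S,5R)-4,5-(carbonyldioxy)-2,6,6-trimethylcyclohex-2-en-1-one (cis-fused cyclic carbonate)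
Conditions: 1,1'-carbonyldiimidazole (1.5 equiv), toluene, 60 °C
Reagents that add atoms: 1,1'-carbonyldiimidazole, O=C(n1ccnc1)n1ccnc1
Why: two acyl substitutions (the second intramolecular) convert the cis-1,2-diol into the cyclic carbonate, chosen because acyl-type oxygens are inert to SnCl4 and cannot attack a cation in step 8.

Step 5
Reactants: 5 (4S,5R)-4,5-(carbonyldioxy)-2,6,6-trimethylcyclohex-2-en-1-one
Product: 7 (4S,5R)-4,5-(carbonyldioxy)-2,6,6-trimethylcyclohex-1-en-1-yl trifluoromethanesulfonate, via lithium enolate 6 (not isolated)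
Conditions: LiBH(s-Bu)3 (1.05 equiv), THF, −78 °C; then PhNTf2, −78 → 0 °C
Reagents that add atoms: N-phenylbis(trifluoromethanesulfonimide), O=S(=O)(N(c1ccccc1)S(=O)(=O)C(F)(F)F)C(F)(F)F
Why: conjugate hydride addition to the β-unsubstituted enone (carbonyl shielded by the gem-dimethyl group; the carbonate is not attacked at −78 °C) gives the tetrasubstituted enolate regiospecifically, which is trapped on oxygen as the enol triflate.

Step 6
Reactants: 7 (4S,5R)-4,5-(carbonyldioxy)-2,6,6-trimethylcyclohex-1-en-1-yl trifluoromethanesulfonate; 8 2-cyanoethylzinc bromide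
Product: 9 3-[(4S,5R)-4,5-(carbonyldioxy)-2,6,6-trimethylcyclohex-1-en-1-yl]propanenitrile
Conditions: 8 (1.8 equiv, 0.5 M in THF), Pd(OAc)2 (4 mol %), SPhos (8 mol %), THF, 55 °C
Reagents that add atoms: none
Why: Negishi sp2–sp3 cross-coupling: the bulky biaryl phosphine allows oxidative addition and reductive elimination at the doubly flanked alkenyl triflate and suppresses β-hydride elimination, and the neutral organozinc leaves the carbonate untouched.

Step 7
Reactants: 9 3-[(4S,5R)-4,5-(carbonyldioxy)-2,6,6-trimethylcyclohex-1-en-1-yl]propanenitrile; 10 methyl bromoacetate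
Product: 12 methyl 5-[(4S,5R)-4,5-(carbonyldioxy)-2,6,6-trimethylcyclohex-1-en-1-yl]-3-oxopentanoate (cyclization precursor), via bromozinc enaminoester 11 (not isolated)
Conditions: Zn dust (TMSCl-activated), THF, reflux, slow addition of 10; then 1 M aq HCl, THF, 23 °C
Reagents that add atoms: water, O
Why: Blaise reaction: the zinc ester enolate (Reformatsky reagent) adds to the nitrile and dilute acid hydrolyses the zinc enaminoester to the β-keto ester; the reagent attacks neither the carbonate nor the tetrasubstituted olefin.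

Step 8
Reactants: 12 methyl 5-[(4S,5R)-4,5-(carbonyldioxy)-2,6,6-trimethylcyclohex-1-en-1-yl]-3-oxopentanoate (ring carbons 1/2/3/4/5/6 = labdane C5/C10/C1/C2/C3/C4; chain = C6–C9; ester carbon = C11)
Product: 13 trans-fused bicyclic 8-oxo C11 methyl ester 2,3-carbonate (2-O and 3-O cis to 5-H and trans to the C10 methyl; 9-CO2Me equatorial and cis to the C10 methyl)
Conditions: SnCl4 (2.5 equiv), CH2Cl2, 0 → 23 °C; aqueous work-up
Reagents that add atoms: none
Why: SnCl4 binds the β-keto ester as its chlorostannyl enolate and the HCl set free protonates the tetrasubstituted C5=C10 olefin at C5; the tertiary C10 cation is then captured by the enol carbon C9, which forms C9–C10. The closest known reaction type is the SnCl4-promoted cation–olefin cyclization of olefinic β-keto esters to trans-fused 2-carbomethoxydecalones. Ring B closes through a chair, 6-endo-trig at the olefin and 6-(enolendo) at the enol, with the C5–C6 bond and the new C9–C10 bond both equatorial on ring A. This puts the C10 methyl axial and anti to the axial 5-H (trans fusion, C5 and C10), and C9 ends with the ester equatorial because the β-keto ester equilibrates through its enol. The step needs one face of ring A: protonation at C5 is reversible, so the product should arise from the chair with the C2 oxygen equatorial and the C3 oxygen axial, the only one that keeps the C2 oxygen away from the axial C4 and C10 methyls, and this fixes C5, C9 and C10 relative to C2 and C3. It also needs C9 capture to outrun proton loss and any reaction of the ring oxygens, which the cyclic carbonate secures: its oxygens do not ionise with SnCl4 and cannot add across the ring to the C10 cation.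

Step 9
Reactants: 13 trans-fused bicyclic 8-oxo C11 methyl ester 2,3-carbonate
Product: 14 2,3,8,11-tetrol (9-hydroxymethyl-4,4,10-trimethyl-trans-decalin-2,3,8-triol; C8 epimers)
Conditions: LiAlH4 (excess), THF, 0 °C → reflux; Rochelle salt work-up
Reagents that add atoms: none
Why: hydride reduction of ketone, ester and carbonate in one operation; the C8 carbinol is of no consequence (it is oxidised in step 12) and C9 is no longer next to an enolisable carbonyl.

Step 10
Reactants: 14 2,3,8,11-tetrol
Product: 15 11-O-TBS 2,3,8-triol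
Conditions: TBSCl (1.1 equiv), imidazole, CH2Cl2–DMF, 0 °C
Reagents that add atoms: tert-butyldimethylsilyl chloride, CC(C)(C)[Si](C)(C)Cl
Why: silylation selects the only primary hydroxyl (C11) over three secondary ones.

Step 11
Reactants: 15 11-O-TBS 2,3,8-triol
Product: 16 2,3-O-isopropylidene 11-O-TBS 8-ol
Conditions: Me2C(OMe)2, pyridinium tosylate (cat.), acetone, 23 °C
Reagents that add atoms: 2,2-dimethoxypropane, COC(C)(C)OC
Why: transketalisation gives the acetonide on the only cis-1,2-diol; the isolated C8 hydroxyl cannot form a cyclic ketal.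

Step 12
Reactants: 16 2,3-O-isopropylidene 11-O-TBS 8-ol
Product: 17 2,3-O-isopropylidene 11-O-TBS 8-ketone
Conditions: Dess–Martin periodinane, NaHCO3, CH2Cl2, 0 → 23 °C
Reagents that add atoms: none
Why: Dess–Martin oxidation of the secondary alcohol under buffered, non-basic conditions that do not eliminate the β-silyloxy group or epimerise C9 away from its favoured equatorial arrangement.

Step 13
Reactants: 17 2,3-O-isopropylidene 11-O-TBS 8-ketone
Product: 19 7-en-8-yl triflate (2,3-acetonide; 11-OTBS), via lithium 7-en-8-olate 18 (not isolated)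
Conditions: LiN(iPr)2 (1.1 equiv), THF, −78 °C (ketone added to base); then N-(5-chloro-2-pyridyl)triflimide, −78 °C
Reagents that add atoms: N-(5-chloro-2-pyridyl)bis(trifluoromethanesulfonimide), O=S(=O)(N(c1ccc(Cl)cn1)S(=O)(=O)C(F)(F)F)C(F)(F)F
Why: kinetic deprotonation by the hindered amide at the methylene C7 (C9 is a methine next to quaternary C10) and O-triflation at −78 °C fix the double bond at C7=C8.

Step 14
Reactants: 19 7-en-8-yl triflate
Product: 20 8-methyl-7-ene (2,3-acetonide; 11-OTBS)
Conditions: MeMgBr (1.5 equiv), Fe(acac)3 (5 mol %), THF–NMP, −30 → 0 °C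
Reagents that add atoms: methylmagnesium bromide, C[Mg]Br
Why: iron-catalysed Kumada-type cross-coupling of an alkenyl triflate with MeMgBr installs C17 without moving the double bond.

Step 15
Reactants: 20 8-methyl-7-ene (2,3-acetonide; 11-OTBS)
Product: 21 2,3-O-isopropylidene 7-en-11-ol
Conditions: Bu4NF, THF, 23 °C
Reagents that add atoms: none
Why: fluoride cleaves the primary silyl ether; acetonide and olefin are inert.

Step 16
Reactants: 22 (R)-2-methylbutane-1,4-diol
Product: 23 (R)-2-methyl-4-(trityloxy)butan-1-ol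
Conditions: TrCl (1.0 equiv), Et3N, DMAP (cat.), CH2Cl2, 0 °C
Reagents that add atoms: trityl chloride, ClC(c1ccccc1)(c1ccccc1)c1ccccc1
Why: the very bulky trityl chloride should react preferentially at the unbranched 4-hydroxyl (the 1-hydroxyl is β-branched); the minor regioisomer and bis-ether are removed by chromatography.

Step 17
Reactants: 23 (R)-2-methyl-4-(trityloxy)butan-1-ol
Product: 24 (R)-1-iodo-2-methyl-4-(trityloxy)butane
Conditions: I2, PPh3, imidazole, CH2Cl2, 0 → 23 °C
Reagents that add atoms: iodine, II
Why: Appel-type iodination by SN2 displacement of the oxyphosphonium at the primary carbon; the stereocentre is not involved and imidazole protects the trityl ether from acid.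

Step 18
Reactants: 24 (R)-1-iodo-2-methyl-4-(trityloxy)butane
Product: 25 [(R)-2-methyl-4-(trityloxy)butyl]triphenylphosphonium iodide
Conditions: PPh3 (1.5 equiv), iPr2NEt (cat.), MeCN, reflux
Reagents that add atoms: triphenylphosphine, c1ccccc1P(c1ccccc1)c1ccccc1
Why: SN2 quaternisation of PPh3 by the primary iodide.

Step 19
Reactants: 21 2,3-O-isopropylidene 7-en-11-ol
Product: 26 2,3-O-isopropylidene 7-en-11-al
Conditions: Dess–Martin periodinane, NaHCO3, CH2Cl2, 0 °C; used at once
Reagents that add atoms: none
Why: buffered Dess–Martin oxidation gives the β,γ-unsaturated aldehyde without a base that could epimerise C9 or move the double bond into conjugation.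

Step 20
Reactants: 25 [(R)-2-methyl-4-(trityloxy)butyl]triphenylphosphonium iodide; 26 2,3-O-isopropylidene 7-en-11-al
Product: 28 (11Z)-15-O-trityl 2,3-O-isopropylidene labda-7,11-diene, via phosphorus ylide 27 (not isolated)
Conditions: 25, NaN(SiMe3)2, THF, −78 → 0 °C; then 26, −78 → 23 °C
Reagents that add atoms: none
Why: Wittig olefination with a salt-free non-stabilised ylide at low temperature, where addition to the formyl group should be faster than deprotonation at C9; the Z geometry is irrelevant because the bond is reduced next.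

Step 21
Reactants: 28 (11Z)-15-O-trityl 2,3-O-isopropylidene labda-7,11-diene
Product: 29 15-O-trityl 2,3-O-isopropylidene labd-7-ene
Conditions: 2-nitrobenzenesulfonylhydrazide (excess, in portions), Et3N, CH2Cl2, 23 °C
Reagents that add atoms: none
Why: diimide reduction (concerted syn transfer of two hydrogens) is much faster at the 1,2-disubstituted C11=C12 bond than at the trisubstituted ring C7=C8 bond and leaves trityl ether and acetonide alone.

Step 22
Reactants: 29 15-O-trityl 2,3-O-isopropylidene labd-7-ene
Product: 30 labd-7-ene-2,3,15-triol (2,3-cis; configuration as in the target)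
Conditions: TsOH·H2O (0.2 equiv), MeOH, 23 °C
Reagents that add atoms: none
Why: acid-catalysed methanolysis removes the trityl ether (SN1) and the acetonide (transketalisation) together; the trisubstituted olefin should be stable to catalytic acid at room temperature.

Step 23
Reactants: 30 labd-7-ene-2,3,15-triol
Product: 31 CNP0144124.1 (2,15-di-O-acetyl-labd-7-ene-2,3,15-triol; 2S,3R,5S,9R,10S,13S)
Conditions: Ac2O (2.2 equiv), pyridine, CH2Cl2, 0 °C, no DMAP
Reagents that add atoms: acetic anhydride, CC(=O)OC(C)=O
Why: a limited amount of Ac2O should esterify the primary C15 and the equatorial C2 hydroxyl, while the axial C3 hydroxyl next to the gem-dimethyl group reacts far more slowly.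

**Compound list**
1 | ketoisophorone | CC1=CC(=O)CC(C)(C)C1=O | starting material
2 | (±)-5-acetoxy-2,6,6-trimethylcyclohex-2-ene-1,4-dione | CC(=O)OC1C(=O)C=C(C)C(=O)C1(C)C | intermediate
3 | (4S,5R)-5-acetoxy-4-hydroxy-2,6,6-trimethylcyclohex-2-en-1-one | O=C1C(C)=C[C@H](O)[C@H](OC(C)=O)C1(C)C | intermediate
4 | (4S,5R)-4,5-dihydroxy-2,6,6-trimethylcyclohex-2-en-1-one | O=C1C(C)=C[C@H](O)[C@H](O)C1(C)C | intermediate
5 | (4S,5R)-4,5-(carbonyldioxy)-2,6,6-trimethylcyclohex-2-en-1-one | O=C1C(C)=C[C@@H]2OC(=O)O[C@@H]2C1(C)C | intermediate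
6 | lithium (4S,5R)-4,5-(carbonyldioxy)-2,6,6-trimethylcyclohex-1-en-1-olate | [Li+].[O-]C1=C(C)C[C@@H]2OC(=O)O[C@@H]2C1(C)C | intermediate (not isolated)
7 | (4S,5R)-4,5-(carbonyldioxy)-2,6,6-trimethylcyclohex-1-en-1-yl trifluoromethanesulfonate | FC(F)(F)S(=O)(=O)OC1=C(C)C[C@@H]2OC(=O)O[C@@H]2C1(C)C | intermediate
8 | 2-cyanoethylzinc bromide | N#CCC[Zn]Br | starting material
9 | 3-[(4S,5R)-4,5-(carbonyldioxy)-2,6,6-trimethylcyclohex-1-en-1-yl]propanenitrile | N#CCCC1=C(C)C[C@@H]2OC(=O)O[C@@H]2C1(C)C | intermediate
10 | methyl bromoacetate | COC(=O)CBr | starting material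
11 | bromozinc (Z)-enaminoester (Blaise adduct of 9) | COC(=O)/C=C(\N[Zn]Br)CCC1=C(C)C[C@@H]2OC(=O)O[C@@H]2C1(C)C | intermediate (not isolated)
12 | methyl 5-[(4S,5R)-4,5-(carbonyldioxy)-2,6,6-trimethylcyclohex-1-en-1-yl]-3-oxopentanoate | COC(=O)CC(=O)CCC1=C(C)C[C@@H]2OC(=O)O[C@@H]2C1(C)C | intermediate (cyclization precursor)
13 | trans-fused bicyclic 8-oxo C11 methyl ester 2,3-carbonate | COC(=O)[C@@H]1C(=O)CC[C@@H]2C(C)(C)[C@H]3OC(=O)O[C@H]3C[C@@]12C | intermediate (cyclization product)
14 | 2,3,8,11-tetrol (C8 epimers) | OC[C@@H]1C(O)CC[C@@H]2C(C)(C)[C@@H](O)[C@@H](O)C[C@@]12C | intermediate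
15 | 11-O-TBS 2,3,8-triol (C8 epimers) | CC(C)(C)[Si](C)(C)OC[C@@H]1C(O)CC[C@@H]2C(C)(C)[C@@H](O)[C@@H](O)C[C@@]12C | intermediate
16 | 2,3-O-isopropylidene 11-O-TBS 8-ol (C8 epimers) | CC(C)(C)[Si](C)(C)OC[C@@H]1C(O)CC[C@@H]2C(C)(C)[C@H]3OC(C)(C)O[C@H]3C[C@@]12C | intermediate
17 | 2,3-O-isopropylidene 11-O-TBS 8-ketone | CC(C)(C)[Si](C)(C)OC[C@@H]1C(=O)CC[C@@H]2C(C)(C)[C@H]3OC(C)(C)O[C@H]3C[C@@]12C | intermediate
18 | lithium 7-en-8-olate of 17 | [Li+].CC(C)(C)[Si](C)(C)OC[C@@H]1C([O-])=CC[C@@H]2C(C)(C)[C@H]3OC(C)(C)O[C@H]3C[C@@]12C | intermediate (not isolated)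
19 | 7-en-8-yl triflate (2,3-acetonide; 11-OTBS) | CC(C)(C)[Si](C)(C)OC[C@@H]1C(OS(=O)(=O)C(F)(F)F)=CC[C@@H]2C(C)(C)[C@H]3OC(C)(C)O[C@H]3C[C@@]12C | intermediate
20 | 8-methyl-7-ene (2,3-acetonide; 11-OTBS) | CC(C)(C)[Si](C)(C)OC[C@@H]1C(C)=CC[C@@H]2C(C)(C)[C@H]3OC(C)(C)O[C@H]3C[C@@]12C | intermediate
21 | 2,3-O-isopropylidene 7-en-11-ol | OC[C@@H]1C(C)=CC[C@@H]2C(C)(C)[C@H]3OC(C)(C)O[C@H]3C[C@@]12C | intermediate
22 | (R)-2-methylbutane-1,4-diol | OCC[C@@H](C)CO | starting material
23 | (R)-2-methyl-4-(trityloxy)butan-1-ol | OC[C@H](C)CCOC(c1ccccc1)(c1ccccc1)c1ccccc1 | intermediate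
24 | (R)-1-iodo-2-methyl-4-(trityloxy)butane | IC[C@H](C)CCOC(c1ccccc1)(c1ccccc1)c1ccccc1 | intermediate
25 | [(R)-2-methyl-4-(trityloxy)butyl]triphenylphosphonium iodide | [I-].c1ccccc1[P+](c1ccccc1)(c1ccccc1)C[C@H](C)CCOC(c1ccccc1)(c1ccccc1)c1ccccc1 | intermediate
26 | 2,3-O-isopropylidene 7-en-11-al | O=C[C@@H]1C(C)=CC[C@@H]2C(C)(C)[C@H]3OC(C)(C)O[C@H]3C[C@@]12C | intermediate
27 | [(R)-2-methyl-4-(trityloxy)butylidene]triphenylphosphorane | c1ccccc1P(c1ccccc1)(c1ccccc1)=C[C@H](C)CCOC(c1ccccc1)(c1ccccc1)c1ccccc1 | intermediate (not isolated)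
28 | (11Z)-15-O-trityl 2,3-O-isopropylidene labda-7,11-diene | c1ccccc1C(c1ccccc1)(c1ccccc1)OCC[C@@H](C)/C=C\[C@@H]1C(C)=CC[C@@H]2C(C)(C)[C@H]3OC(C)(C)O[C@H]3C[C@@]12C | intermediate
29 | 15-O-trityl 2,3-O-isopropylidene labd-7-ene | c1ccccc1C(c1ccccc1)(c1ccccc1)OCC[C@@H](C)CC[C@@H]1C(C)=CC[C@@H]2C(C)(C)[C@H]3OC(C)(C)O[C@H]3C[C@@]12C | intermediate
30 | labd-7-ene-2,3,15-triol | OCC[C@@H](C)CC[C@@H]1C(C)=CC[C@@H]2C(C)(C)[C@@H](O)[C@@H](O)C[C@@]12C | intermediate
31 | CNP0144124.1 | CC(=O)OCC[C@@H](C)CC[C@@H]1C(C)=CC[C@@H]2C(C)(C)[C@@H](O)[C@@H](OC(C)=O)C[C@@]12C | target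

**Step count:** 23 steps in total. Longest linear sequence: 20 steps (steps 1–15 and 19–23; steps 16–18 make the side-chain salt 25).

**Steps most likely to fail**

Step 2. The acetoxy-bearing carbon may epimerise too slowly under the reduction conditions, or the facial preference may be weak, giving cis/trans mixtures of low enantiomeric purity. The fallback sets out from 2 and returns at 4. Compound 2 is reduced without asymmetric induction (NaBH4, CeCl3·7H2O, MeOH, −78 °C; hydride should enter anti to the acetoxy group) to the racemic cis-hydroxy acetate F1. F1 is esterified at O4 with (S)-O-acetylmandelic acid (dicyclohexylcarbodiimide, DMAP), and the diastereomeric esters are separated by chromatography or crystallisation. The (4S,5R) mandelate F2 is methanolysed (HCl, MeOH) to diol 4.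

Step 8. Proton loss from the C10 cation to olefin isomers may outrun capture by C9 on the carbonate-deactivated ring (the 1(10)-ene places the C2 oxygen in an allylic position open to Lewis-acid ionisation), or the two faces of ring A may not be discriminated well.

Step 20. The basic ylide may deprotonate the aldehyde at C9, which is both α to the formyl group and allylic, causing epimerisation or conjugation, and addition to the hindered formyl group may be slow. The fallback sets out from 26 (with iodide 24) and returns at 29, so step 21 is not needed. Iodide 24 is converted into the organocerium reagent (t-BuLi, Et2O, −78 °C; then CeCl3, THF), which is weakly basic and should add to 26 to give the C11 carbinol F3. F3 is converted with 1,1'-thiocarbonyldiimidazole (DMAP, toluene, 80 °C) into the thiocarbonylimidazolide F4. Barton–McCombie deoxygenation of F4 (Bu3SnH, azobisisobutyronitrile, toluene, 90 °C) gives 29.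

**Further compounds**
F1 | step 2 | racemic cis-5-acetoxy-4-hydroxy-2,6,6-trimethylcyclohex-2-en-1-one (one enantiomer drawn) | O=C1C(C)=C[C@H](O)[C@H](OC(C)=O)C1(C)C
F2 | step 2 | (4S,5R)-5-acetoxy-2,6,6-trimethyl-1-oxocyclohex-2-en-4-yl (S)-O-acetylmandelate | O=C1C(C)=C[C@H](OC(=O)[C@@H](OC(C)=O)c2ccccc2)[C@H](OC(C)=O)C1(C)C
F3 | step 20 | 11-hydroxy 15-O-trityl 2,3-O-isopropylidene labd-7-ene (C11 epimers) | c1ccccc1C(c1ccccc1)(c1ccccc1)OCC[C@@H](C)CC(O)[C@@H]1C(C)=CC[C@@H]2C(C)(C)[C@H]3OC(C)(C)O[C@H]3C[C@@]12C
F4 | step 20 | 11-O-(imidazol-1-ylthiocarbonyl) derivative of F3 | c1ccccc1C(c1ccccc1)(c1ccccc1)OCC[C@@H](C)CC(OC(=S)n4ccnc4)[C@@H]1C(C)=CC[C@@H]2C(C)(C)[C@H]3OC(C)(C)O[C@H]3C[C@@]12C
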